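**Retrosynthetic overview**
1. Licoleafol ⇐ its tris-silyl ether (fluoride). The (E)-CH2OH comes from SeO2/t-BuOOH oxidation of the (E)-methyl of an 8-prenyl group.
2. The 8-prenyl group ⇐ a 5-O-prenyl ether, relayed O5 → C6 → C8 by a domino para-Claisen–Cope rearrangement (no direct C-prenylation).
3. The C2–aryl bond and (2S) ⇐ palladium-catalysed enantioselective conjugate addition of a catechol-protected arylboronic acid to an intact chromone (no chalcone, no oxa-Michael closure).
4. The chromone ⇐ 5,7-dihydroxychromone (7-O-silylation, then 5-O-Mitsunobu prenylation); the boronic acid ⇐ 4-bromocatechol.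
5. Rings: A and C are bought fused as the chromone and ring B arrives whole in the boronic acid. No ring is built; ring C goes from pyranone to chiral dihydropyranone in the arylation.

Abbreviations: TBS = tert-butyldimethylsilyl; prenyl = 3-methylbut-2-en-1-yl; fod = 6,6,7,7,8,8,8-heptafluoro-2,2-dimethyloctane-3,5-dionate; (R)-t-BuPyOx = (R)-4-tert-butyl-2-(pyridin-2-yl)-4,5-dihydrooxazole.

Assumption: the (R)-ligand is taken to give (2S), by analogy with the (S)-ligand giving (R)-configured products from cyclic enones and chromones; the first run is checked by CD against the natural product and the ligand antipode is used if the sense is opposite.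

**Step 1**
Reactants: 1 4-bromocatechol
Product: 2 4-bromo-1,2-bis(tert-butyldimethylsilyloxy)benzene
Conditions: TBSCl (2.4 equiv), imidazole (5 equiv), DMF, rt
Reagents that add atoms: tert-butyldimethylsilyl chloride, CC(C)(C)[Si](C)(C)Cl
Why: Imidazole-promoted silyl ether formation caps both catechol oxygens with a group that survives organolithium, palladium, Lewis-acid and peroxide steps and leaves with fluoride at the end.

**Step 2**
Reactants: 2 4-bromo-1,2-bis(tert-butyldimethylsilyloxy)benzene
Product: 5 3,4-bis(tert-butyldimethylsilyloxy)phenylboronic acid, via aryllithium 3 (not isolated), via lithium aryltriisopropoxyborate 4 (not isolated)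
Conditions: n-BuLi (1.1 equiv), THF, −78 °C; B(OiPr)3 (1.5 equiv), −78 °C to rt; 1 M HCl, 0 °C
Reagents that add atoms: triisopropyl borate, CC(C)OB(OC(C)C)OC(C)C (boron); water, O (the two B–OH oxygens); n-butyllithium, [Li]CCCC (lithium of 3 and 4 only)
Why: Lithiation–borylation, in which bromine–lithium exchange at −78 °C outruns attack on the aryl silyl ethers (the lithium is not ortho to a silyloxy group, so no silyl migration), the borate traps the aryllithium as an ate complex, and brief cold acid hydrolysis frees the boronic acid.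

**Step 3**
Reactants: 6 5,7-dihydroxychromone
Product: 7 7-(tert-butyldimethylsilyloxy)-5-hydroxy-4H-chromen-4-one
Conditions: TBSCl (1.05 equiv), imidazole (2 equiv), DMF, 0 °C
Reagents that add atoms: tert-butyldimethylsilyl chloride, CC(C)(C)[Si](C)(C)Cl
Why: Regioselective silyl ether formation, because the 7-OH is the acidic, unhindered phenol while the 5-OH is locked in a hydrogen bond to the C4 carbonyl and does not react with one equivalent of TBSCl.

**Step 4**
Reactants: 7 7-(tert-butyldimethylsilyloxy)-5-hydroxy-4H-chromen-4-one; 8 prenyl alcohol (3-methylbut-2-en-1-ol)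
Product: 9 7-(tert-butyldimethylsilyloxy)-5-(prenyloxy)-4H-chromen-4-one
Conditions: PPh3 (1.5 equiv), DIAD (1.5 equiv), THF, 0 °C to rt
Reagents that add atoms: none
Why: Mitsunobu etherification alkylates the chelated 5-OH under neutral conditions that spare the aryl silyl ether, giving the unrearranged primary prenyl ether by SN2 attack on the oxyphosphonium ion; the ether masks the chelating 5-OH for step 5 and carries the C5 unit for step 6.

**Step 5**
Reactants: 9 7-(tert-butyldimethylsilyloxy)-5-(prenyloxy)-4H-chromen-4-one; 5 3,4-bis(tert-butyldimethylsilyloxy)phenylboronic acid (2 equiv)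
Product: 10 (2S)-2-[3,4-bis(tert-butyldimethylsilyloxy)phenyl]-7-(tert-butyldimethylsilyloxy)-5-(prenyloxy)chroman-4-one
Conditions: Pd(OCOCF3)2 (10 mol%), (R)-t-BuPyOx (12 mol%), NH4PF6 (30 mol%), H2O (5 equiv), ClCH2CH2Cl, 60 °C
Reagents that add atoms: none
Why: Palladium-catalysed asymmetric conjugate addition of an arylboronic acid to a chromone, in which the aryl group is transferred to a cationic divalent palladium pyridine–oxazoline complex, adds across C2=C3 on the face chosen by the ligand to set (2S), and the palladium enolate is protonated by water without base, so the ring does not open to a chalcone and the trisubstituted prenyl alkene does not insert.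

**Step 6**
Reactants: 10 (2S)-2-[3,4-bis(tert-butyldimethylsilyloxy)phenyl]-7-(tert-butyldimethylsilyloxy)-5-(prenyloxy)chroman-4-one
Product: 13 (2S)-2-[3,4-bis(tert-butyldimethylsilyloxy)phenyl]-7-(tert-butyldimethylsilyloxy)-5-hydroxy-8-prenylchroman-4-one, via Claisen dienone 11 (not isolated), via Cope dienone 12 (not isolated)
Conditions: Eu(fod)3 (10 mol%), CHCl3, 60 °C, sealed tube
Reagents that add atoms: none
Why: Lewis-acid-catalysed domino para-Claisen–Cope rearrangement, in which trivalent europium bound at the C4 carbonyl and O5 speeds the [3,3] shift from O5 to C6, the crowded reverse-prenyl dienone relays by a second [3,3] shift to C8, and tautomerisation gives the chelated 5-OH phenol, all without touching C2.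

**Step 7**
Reactants: 13 (2S)-2-[3,4-bis(tert-butyldimethylsilyloxy)phenyl]-7-(tert-butyldimethylsilyloxy)-5-hydroxy-8-prenylchroman-4-one
Product: 14 (2S)-2-[3,4-bis(tert-butyldimethylsilyloxy)phenyl]-7-(tert-butyldimethylsilyloxy)-5-hydroxy-8-[(2E)-4-hydroxy-3-methylbut-2-en-1-yl]chroman-4-one
Conditions: SeO2 (25 mol%), t-BuOOH (5.5 M in decane, 3 equiv), salicylic acid (10 mol%), CH2Cl2, 0 °C to rt
Reagents that add atoms: tert-butyl hydroperoxide, CC(C)(C)OO (net source of the new oxygen); selenium dioxide, O=[Se]=O (hands that oxygen to carbon and is re-formed)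
Why: Catalytic SeO2/t-BuOOH allylic oxidation (ene reaction, then [2,3]-sigmatropic shift of the allylseleninic acid) hydroxylates only the methyl group trans to the benzylic chain, which fixes the (E) geometry, and at room temperature the flavanone is neither dehydrogenated nor opened.

**Step 8**
Reactants: 14 (2S)-2-[3,4-bis(tert-butyldimethylsilyloxy)phenyl]-7-(tert-butyldimethylsilyloxy)-5-hydroxy-8-[(2E)-4-hydroxy-3-methylbut-2-en-1-yl]chroman-4-one
Product: 15 licoleafol, (2S)-2-(3,4-dihydroxyphenyl)-5,7-dihydroxy-8-[(2E)-4-hydroxy-3-methylbut-2-en-1-yl]chroman-4-one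
Conditions: HF·pyridine, pyridine, THF, 0 °C to rt
Reagents that add atoms: none
Why: Fluoride desilylation of the three aryl silyl ethers in a buffered, weakly acidic medium that does not enolise or ring-open the flavanone (C2 stays S) and does not ionise the allylic alcohol or cyclise it onto the 7-OH.

**Compound list**
1 | 4-bromocatechol (4-bromobenzene-1,2-diol) | Oc1ccc(Br)cc1O | starting material
2 | 4-bromo-1,2-bis(TBSO)benzene | Brc1ccc(O[Si](C)(C)C(C)(C)C)c(O[Si](C)(C)C(C)(C)C)c1 | intermediate
3 | [3,4-bis(TBSO)phenyl]lithium | [Li]c1ccc(O[Si](C)(C)C(C)(C)C)c(O[Si](C)(C)C(C)(C)C)c1 | intermediate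
4 | lithium [3,4-bis(TBSO)phenyl]triisopropoxyborate | [Li+].CC(C)O[B-](OC(C)C)(OC(C)C)c1ccc(O[Si](C)(C)C(C)(C)C)c(O[Si](C)(C)C(C)(C)C)c1 | intermediate
5 | 3,4-bis(TBSO)phenylboronic acid | OB(O)c1ccc(O[Si](C)(C)C(C)(C)C)c(O[Si](C)(C)C(C)(C)C)c1 | intermediate
6 | 5,7-dihydroxychromone (5,7-dihydroxy-4H-chromen-4-one) | Oc1cc(O)cc2occc(=O)c12 | starting material
7 | 7-(TBSO)-5-hydroxy-4H-chromen-4-one | Oc1cc(O[Si](C)(C)C(C)(C)C)cc2occc(=O)c12 | intermediate
8 | prenyl alcohol (3-methylbut-2-en-1-ol) | CC(C)=CCO | starting material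
9 | 7-(TBSO)-5-(prenyloxy)-4H-chromen-4-one | CC(C)=CCOc1cc(O[Si](C)(C)C(C)(C)C)cc2occc(=O)c12 | intermediate
10 | (2S)-2-[3,4-bis(TBSO)phenyl]-7-(TBSO)-5-(prenyloxy)chroman-4-one | CC(C)=CCOc1cc(O[Si](C)(C)C(C)(C)C)cc2O[C@H](c3ccc(O[Si](C)(C)C(C)(C)C)c(O[Si](C)(C)C(C)(C)C)c3)CC(=O)c12 | intermediate
11 | Claisen dienone: (2S)-2-[3,4-bis(TBSO)phenyl]-7-(TBSO)-6-(2-methylbut-3-en-2-yl)-2,3-dihydro-4H-chromene-4,5(6H)-dione, both C6 epimers | C=CC(C)(C)C1C(=O)C2=C(O[C@H](c3ccc(O[Si](C)(C)C(C)(C)C)c(O[Si](C)(C)C(C)(C)C)c3)CC2=O)C=C1O[Si](C)(C)C(C)(C)C | intermediate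
12 | Cope dienone: (2S)-2-[3,4-bis(TBSO)phenyl]-7-(TBSO)-8-prenyl-2,3-dihydro-4H-chromene-4,5(8H)-dione, both C8 epimers | CC(C)=CCC1C(O[Si](C)(C)C(C)(C)C)=CC(=O)C2=C1O[C@H](c1ccc(O[Si](C)(C)C(C)(C)C)c(O[Si](C)(C)C(C)(C)C)c1)CC2=O | intermediate
13 | (2S)-2-[3,4-bis(TBSO)phenyl]-7-(TBSO)-5-hydroxy-8-prenylchroman-4-one | CC(C)=CCc1c(O[Si](C)(C)C(C)(C)C)cc(O)c2c1O[C@H](c1ccc(O[Si](C)(C)C(C)(C)C)c(O[Si](C)(C)C(C)(C)C)c1)CC2=O | intermediate
14 | (2S)-2-[3,4-bis(TBSO)phenyl]-7-(TBSO)-5-hydroxy-8-[(2E)-4-hydroxy-3-methylbut-2-en-1-yl]chroman-4-one | C/C(=C\Cc1c(O[Si](C)(C)C(C)(C)C)cc(O)c2c1O[C@H](c1ccc(O[Si](C)(C)C(C)(C)C)c(O[Si](C)(C)C(C)(C)C)c1)CC2=O)CO | intermediate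
15 | licoleafol, (2S)-2-(3,4-dihydroxyphenyl)-5,7-dihydroxy-8-[(2E)-4-hydroxy-3-methylbut-2-en-1-yl]chroman-4-one | C/C(=C\Cc1c(O)cc(O)c2c1O[C@H](c1ccc(O)c(O)c1)CC2=O)CO | target

**Totals**
Total step count: 8. Longest linear sequence: 6 steps (6 → 15 through steps 3 to 8; the branch from 1 through steps 1, 2, 5 to 8 is equally long).

**Three steps most likely to fail**

Step 5 (asymmetric arylation of the chromone). The 5,7-dioxygenated chromone is an electron-rich acceptor, the boronic acid can protodeboronate, and the enantiomeric excess may fall short. The fallback sets out from 9 (with aryl bromide 2, so step 2 is not needed) and comes back at 10. It forms the C2–aryl bond first and sets the stereocentre by hydride delivery instead of aryl delivery. Chromone 9 is zincated at C2 with TMPZnCl·LiCl (THF, −20 °C to rt) to give [7-(TBSO)-5-(prenyloxy)-4-oxo-4H-chromen-2-yl]zinc chloride F1. This is coupled in the same flask with 2 (Pd(OAc)2, SPhos; Negishi coupling) to give the flavone 2-[3,4-bis(TBSO)phenyl]-7-(TBSO)-5-(prenyloxy)-4H-chromen-4-one F2. Enantioselective copper hydride 1,4-reduction of F2 (Cu(OAc)2, the DTBM-SEGPHOS enantiomer that gives 2S, (EtO)2MeSiH, t-BuOH, toluene, 0 °C), then mild hydrolysis of the silyl enol ether, gives 10.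

Step 6 (domino para-Claisen–Cope). Dienone 11 can tautomerise to the 6-(1,1-dimethylallyl) phenol instead of relaying to C8, the prenyl group can be lost, and Lewis acid with heat could erode C2. The fallback sets out from 6 and comes back at 13. It brings the side-chain carbon in from O7 by an ortho-Claisen shift, finishes it by metathesis, and sets the stereocentre afterwards.
- 6 is O-allylated at the free 7-OH (allyl bromide, K2CO3, acetone, reflux) to 7-(allyloxy)-5-hydroxychromone F3.
- Heating (N,N-diethylaniline, 200 °C) gives 8-allyl-5,7-dihydroxychromone F4; the chelated 5-OH fixes the bond pattern so that C8 is attacked.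
- TBSCl/imidazole silylates the 7-OH to 8-allyl-7-(TBSO)-5-hydroxychromone F5.
- Cross-metathesis with 2-methyl-2-butene (second-generation Grubbs catalyst, 40 °C) gives 7-(TBSO)-5-hydroxy-8-prenylchromone F6.
- The arylation of step 5, run on F6 with 5, gives 13 directly. This arylation is itself a weak point, because the free chelating 5-OH and the 8-substituent are untested in that reaction.

Step 7 (SeO2 allylic oxidation). Conversion may be modest, over-oxidation to the enal is expected as a by-product, and the polyoxygenated flavanone may be attacked by the peroxide. The fallback sets out from 13 and comes back at 14, and it builds the oxidised terminus by metathesis and reduction instead of C–H oxidation. Cross-metathesis of the prenyl group of 13 with excess methacrolein (second-generation Hoveyda–Grubbs catalyst, CH2Cl2, 40 °C; E-selective for the 2-methyl enal) gives (2E)-4-[(2S)-2-[3,4-bis(TBSO)phenyl]-7-(TBSO)-5-hydroxy-4-oxochroman-8-yl]-2-methylbut-2-enal F7. Aldehyde-selective reduction (NaBH4, EtOH–CH2Cl2, −78 °C; the chelated, electron-rich C4 ketone is left alone) gives 14.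

**Further compounds**
F1 | step 5 | [7-(TBSO)-5-(prenyloxy)-4-oxo-4H-chromen-2-yl]zinc chloride | Cl[Zn]c1cc(=O)c2c(OCC=C(C)C)cc(O[Si](C)(C)C(C)(C)C)cc2o1
F2 | step 5 | 2-[3,4-bis(TBSO)phenyl]-7-(TBSO)-5-(prenyloxy)-4H-chromen-4-one | CC(C)=CCOc1cc(O[Si](C)(C)C(C)(C)C)cc2oc(-c3ccc(O[Si](C)(C)C(C)(C)C)c(O[Si](C)(C)C(C)(C)C)c3)cc(=O)c12
F3 | step 6 | 7-(allyloxy)-5-hydroxychromone | Oc1cc(OCC=C)cc2occc(=O)c12
F4 | step 6 | 8-allyl-5,7-dihydroxychromone | C=CCc1c(O)cc(O)c2c1occc2=O
F5 | step 6 | 8-allyl-7-(TBSO)-5-hydroxychromone | C=CCc1c(O[Si](C)(C)C(C)(C)C)cc(O)c2c1occc2=O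
F6 | step 6 | 7-(TBSO)-5-hydroxy-8-prenylchromone | CC(C)=CCc1c(O[Si](C)(C)C(C)(C)C)cc(O)c2c1occc2=O
F7 | step 7 | (2E)-4-[(2S)-2-[3,4-bis(TBSO)phenyl]-7-(TBSO)-5-hydroxy-4-oxochroman-8-yl]-2-methylbut-2-enal | C/C(=C\Cc1c(O[Si](C)(C)C(C)(C)C)cc(O)c2c1O[C@H](c1ccc(O[Si](C)(C)C(C)(C)C)c(O[Si](C)(C)C(C)(C)C)c1)CC2=O)C=O
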